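Per cent of the substrate charged is the unit of this bench note, and blue is the flask on the bench, with three other set-ups beside it.

| flask | substrate | partner | remark | time |
|---|---|---|---|---|
| epsilon | 19 mM | 3 equiv | run made earlier |  |
| delta | 19 mM | 2 equiv | run made earlier |  |
| alpha | 19 mM | 4.5 equiv | run made earlier |  |
| ochre | 19 mM | 3.00 equiv | plug flow through a tube for 5.0 d, no back-mixing | 5.0 d |
| red | 19 mM | 3.00 equiv | a single well-mixed tank run continuously and read at steady state, 5.0 d in it on average |  |
| green | 19 mM | 3.00 equiv | a closed flask charged with all of it at once and left for 5.0 d | 5.0 d |
| blue | 19 mM (fed, over 4.00 d) | 3.00 equiv | a stirred flask in which substrate is dosed at a steady rate over 4.00 d without added volume, worked up at 5.0 d | 5.0 d |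

- epsilon (time / d: target / %): 0.417: 7; 0.625: 6; 0.833: 12; 1.25: 18; 2.00: 19; 3.00: 22; 5.00: 12
- delta (time / d: target / %): 0.250: 6; 0.833: 11; 1.25: 13; 2.00: 17; 3.00: 18; 4.00: 16; 5.00: 18
- alpha (time / d: target / %): 0.417: 11; 0.625: 11; 0.833: 13; 1.25: 23; 2.00: 22; 3.00: 20; 5.00: 17

(each reading ± 2 percentage points)

- the stated concentrations are those of everything mixed, before any reaction; amounts are the same in each set-up
- what was read earlier has a scatter of 2 percentage points, one standard deviation
- the feed brings no volume worth counting
- the earlier runs were made in a closed, stirred flask

* the set-up with the highest amount of target at the outlet or at the end, in percent of the substrate put in ("none" if the first two lie within 2 percentage points) (ochre / red / green / blue / none)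
* amount of target at the outlet or at the end, in percent of the substrate put in, ochre
* amount of target at the outlet or at the end, in percent of the substrate put in, red
* amount of target at the outlet or at the end, in percent of the substrate put in, green
* amount of target at the outlet or at the end, in percent of the substrate put in, blue

The highest readings are 18 % in delta and 23 % in alpha, 5 percentage points apart, more than the margin of 2 points, so I do not treat partner as indifferent. But delta at 2 equiv and alpha at 4.5 equiv lie on either side of the 3.00 equiv of the set-ups, so I average them with epsilon into a rough curve for that charge: 18.0 % at 1.25 d, 19.3 % at 2.00 d, 20.0 % at 3.00 d and 15.7 % at 5.00 d.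

Blue holds doses of differing age in one pot, sharing its partner, so as a rough estimate only I let each dose age as if it lay in a closed flask. At work-up its ages run from 1.00 d to 5.0 d. I average the curve over them, starting at the first shared reading, and call the result the age-averaged yield, the curve read through the residence-time distribution: 18.5 %.

Ochre and green each have one age, so I expect 15.7 % from them. Leave blue's pump at its steady rate until 4.00 d, because blue's 18.5 % is more than that by 2.8 points.

The forecast, saying “dosed material ages only 1–5 d, averaging near the batch peak”, gives 15 % for ochre, 13 % for red, 15 % for green and 18 % for blue, with blue best.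

The flasks give 16.1 % for ochre, 12.9 % for red, 16.1 % for green and 19.1 % for blue, with blue best.

    substrate + partner → intermediate + by-product (k = 0.220 /M/h)
    intermediate ⇌ target (K = 6.60, k = 0.160 /h)
    intermediate ⇌ isomer of the product (K = 2.90, k = 0.00170 /h)
    partner → decomposed reagent (k = 0.00170 /h)
    target + by-product → side product (k = 2.10 /M/h)
    partner + target → over-reaction product (k = 0.220 /M/h)

In blue, intermediate and target relax into each other with a half-life of 0.157 d by that step alone, shorter than the 5.0 d of the run. Intermediate and isomer of the product take 12.6 d. Red's ages spread exponentially: 22.1 % lie below 1.25 d, read at half of 18.0 %; 36.8 % lie beyond 5.0 d, guessed at half of 15.7 %; and 41.1 % lie between, read at 18.5 %. That sums to 12.5 %, and red gives 12.9 %.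

All runs come from a simulation on assumed constants, and the scatter is random.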